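**Strategy.** Ring C of the target (O1, C2, C3, C4, C4a, C8a) differs from the furan ring of a 2-arylbenzofuran by one atom, C3. The flavan skeleton is therefore traced back to a flat, achiral 2-arylbenzofuran that already holds rings A and B, with all four phenols as benzyl ethers. Dibromocarbene supplies C3. It bridges the furan C2=C3 bond, the shared bond breaks, and a 3-bromoflavylium salt results. C2–C3 and C3–C4 are then in place and bromine marks the carbon that must bear oxygen. Bromine is exchanged for a ketone whose labile C2 lets one dynamic kinetic resolution set both stereocentres. Feruloylation follows.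

Key step: step 6

**Remarks on the design**
- **Atom map.** Benzofuran O1, C2, C3, C3a and C7a become flavan O1, C2, C4, C4a and C8a. The 4- and 6-benzyloxy groups end at C5 and C7. Precursor and product of the key step fit the target and need no structural correction.
- **Protecting groups.** Benzyl ethers are kept on purpose for the key step.
  - In the flavylium ion O5 and O7 share the positive charge, so silyl or acetal groups would be shed there.
  - Allyl groups would compete for the carbene and for Pd(0).
  - Hydrogenolysis would also saturate the feruloyl C=C bond, so benzyl is swapped for TBS in one telescoped operation before acylation.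
- **Carbene conditions.** The carbene is made without hydroxide, and the cation is released only by cold anhydrous acid with short contact.
- **Access to the benzofuran.**
  - The A ring comes from phloroglucinaldehyde, whose chelated ortho OH tells the three phenols apart without a statistical step or a regioselective iodination.
  - The B ring enters as the acid, at its own oxidation level, so no redox adjustment is needed.
- **Notation.** Racemic compounds are written without stereodescriptors. Telescoped operations count as one step.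
- **Assumption.** The (R,R)-catalyst in step 9 is assigned by the usual model, with the substituted, π-rich C2 side of the ketone taking the place of the aryl group of an aryl ketone. Both catalyst antipodes are commercial, so the mirror-image catalyst is used if the sense proves opposite.

**Step 1**
Reactants: 1 2,4,6-trihydroxybenzaldehyde
Product: 2 2,4-bis(benzyloxy)-6-hydroxybenzaldehyde
Conditions: BnBr (2.05 equiv), K2CO3, DMF, 0 °C to rt
Reagents that add atoms: benzyl bromide, BrCc1ccccc1
Why: Williamson ether synthesis in which the 4-OH and one ortho OH are alkylated, while the last ortho OH is tied up in a strong hydrogen bond to the formyl oxygen and should stay free when the halide is limited to two equivalents.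

**Step 2**
Reactants: 2 2,4-bis(benzyloxy)-6-hydroxybenzaldehyde
Product: 4 [2,4-bis(benzyloxy)-6-hydroxybenzyl]triphenylphosphonium bromide, via salicyl alcohol 3 (not isolated)
Conditions: NaBH4, THF–EtOH, 0 °C; aq NH4Cl, extract, concentrate cold; PPh3·HBr, MeCN, 80 °C
Reagents that add atoms: triphenylphosphine hydrobromide, [Br-].c1ccc(cc1)[PH+](c1ccccc1)c1ccccc1
Why: Borohydride reduction of the aldehyde followed by SN1-type phosphonium salt formation, in which the acid ionises the very electron-rich salicyl alcohol and triphenylphosphine traps the cation before it can alkylate another arene, which is why 3 is carried on crude.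

**Step 3**
Reactants: 5 4-O-methylgallic acid (3,5-dihydroxy-4-methoxybenzoic acid)
Product: 6 benzyl 3,5-bis(benzyloxy)-4-methoxybenzoate
Conditions: BnBr (3.3 equiv), K2CO3, DMF, 60 °C
Reagents that add atoms: benzyl bromide, BrCc1ccccc1
Why: Exhaustive O-alkylation (Williamson ether synthesis plus carboxylate alkylation) raises no selectivity question because every acidic OH is benzylated.

**Step 4**
Reactants: 6 benzyl 3,5-bis(benzyloxy)-4-methoxybenzoate
Product: 7 3,5-bis(benzyloxy)-4-methoxybenzoic acid
Conditions: KOH, THF–MeOH–H2O, 65 °C; then aq HCl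
Reagents that add atoms: potassium hydroxide, [K+].[OH-]
Why: Saponification (BAc2 ester hydrolysis) cleaves only the benzyl ester, since aryl benzyl and aryl methyl ethers are inert to hydroxide.

**Step 5**
Reactants: 7 3,5-bis(benzyloxy)-4-methoxybenzoic acid, 4 [2,4-bis(benzyloxy)-6-hydroxybenzyl]triphenylphosphonium bromide
Product: 10 4,6-bis(benzyloxy)-2-[3,5-bis(benzyloxy)-4-methoxyphenyl]benzofuran, via acid chloride 8 (not isolated), via aryl ester phosphonium salt 9 (not isolated)
Conditions: 7, (COCl)2, cat. DMF, CH2Cl2, rt, evaporate; 4, Et3N (3 equiv), toluene, 110 °C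
Reagents that add atoms: none
Why: Intramolecular Wittig benzofuran synthesis, in which the acid chloride acylates the phenol, triethylamine forms the benzylic ylide, and the ylide attacks the neighbouring ester carbonyl with loss of triphenylphosphine oxide, so that the furan C2=C3 bond forms with unambiguous regiochemistry.

**Step 6**
Reactants: 10 4,6-bis(benzyloxy)-2-[3,5-bis(benzyloxy)-4-methoxyphenyl]benzofuran, 11 bromoform
Product: 14 5,7-bis(benzyloxy)-2-[3,5-bis(benzyloxy)-4-methoxyphenyl]-3-bromochromenylium bromide, via dibromocyclopropane adduct 12 (not isolated), via tert-butyl ketal 13 (not isolated)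
Conditions: CHBr3 (3 equiv), KOtBu (4.5 equiv, in portions), toluene, −20 °C to rt, Ar, dark; cold water wash, dry; HBr (33% in AcOH, 1.5 equiv), Et2O, 0 °C, filter
Reagents that add atoms: hydrogen bromide, Br
Why: tert-Butoxide deprotonates bromoform and α-elimination of bromide gives singlet dibromocarbene, which adds to the furan C2=C3 bond of 10 in a concerted, asynchronous [2+1] cheletropic step (bonding to the nucleophilic C3 runs ahead) and closes the three-membered ring of the cis-fused adduct 12. Adduct 12 should ionise at or below room temperature, the endo bromide leaving while the bond shared by the two rings opens in a disrotatory two-electron electrocyclic process (Woodward–Hoffmann–DePuy rule), so that six-membered ring C arises by enlargement of the bicyclo[3.1.0] unit and not by a cyclisation, driven by the aromatic pyrylium cation that O1, the 5- and 7-benzyloxy groups and the 2-aryl group stabilise. Surplus tert-butoxide parks the cation as the neutral ketal 13, which has no free OH and cannot ring-open, and cold anhydrous HBr ionises it again to salt 14, which should precipitate from ether. The closest known chemistry is the Ciamician–Dennstedt rearrangement of pyrroles and indoles and its oxygen counterpart, the dihalocarbene enlargement of benzofurans to 3-halo-2H-chromenes. No stereocentre is created for good, because the two centres of 12 and the one of 13 are flattened in achiral 14. The step needs attack at the furan bond in preference to the arenes and the benzylic C–H bonds, which the enol-ether character of that bond, raised further by the 4,6-dialkoxy ring and the 2-aryl group, should secure, and it needs a hydroxide-free medium, because the hydroxide adduct of a 3-halopyrylium is prone to Perkin-type ring contraction.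

**Step 7**
Reactants: 14 5,7-bis(benzyloxy)-2-[3,5-bis(benzyloxy)-4-methoxyphenyl]-3-bromochromenylium bromide
Product: 15 racemic 5,7-bis(benzyloxy)-2-[3,5-bis(benzyloxy)-4-methoxyphenyl]-3-bromo-2H-chromene (3-bromoflav-3-ene)
Conditions: NaBH4 (1.2 equiv), MeCN, −20 to 0 °C; aq NaHCO3
Reagents that add atoms: none
Why: Hydride addition to a pyrylium cation, expected at C2 (next to the oxonium oxygen and remote from the peri 5-benzyloxy group) and giving C2 as a racemate that step 9 corrects, while delivery at C4 would do no harm because either alkenyl bromide leads to the same ketone in step 8.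

**Step 8**
Reactants: 15 racemic 3-bromoflav-3-ene
Product: 17 racemic 5,7-bis(benzyloxy)-2-[3,5-bis(benzyloxy)-4-methoxyphenyl]chroman-3-one (flavan-3-one), via alkenyl boronate 16 (not isolated)
Conditions: B2pin2, PdCl2(dppf) (5 mol %), KOAc, 1,4-dioxane, 80 °C; cool; NaBO3·4H2O, THF–H2O, 0 °C to rt, Ar
Reagents that add atoms: sodium perborate, [Na+].[Na+].O[B-]1(O)OO[B-](O)(O)OO1
Why: Miyaura borylation of the cyclic alkenyl bromide followed by mild perborate oxidation of the C–B bond (1,2-migration from boron to oxygen) places oxygen at C3, and tautomerisation delivers the carbonyl group, with benzyl ethers untouched by either stage.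

**Step 9**
Reactants: 17 racemic flavan-3-one
Product: 18 (2R,3R)-5,7-bis(benzyloxy)-2-[3,5-bis(benzyloxy)-4-methoxyphenyl]chroman-3-ol (2,3-cis)
Conditions: RuCl[(R,R)-TsDPEN](p-cymene) (2 mol %), HCO2H–Et3N (5:2), CH2Cl2, 35 °C
Reagents that add atoms: none
Why: Noyori–Ikariya asymmetric transfer hydrogenation run as a dynamic kinetic resolution, a reaction type known for 1-aryl-2-tetralones and other α-aryl cyclic ketones, in which C2–H (flanked by carbonyl, aryl and aryloxy groups) lets the ketone enantiomers interconvert by enolisation in the amine–formic acid medium, the catalyst reduces the (2R)-ketone faster and so fixes C2 as R, and hydride enters anti to the 2-aryl group and sets C3 as R and cis to C2.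

**Step 10**
Reactants: 18 (2R,3R)-tetrabenzyl flavan-3-ol
Product: 20 (2R,3R)-5,7-bis(tert-butyldimethylsilyloxy)-2-[3,5-bis(tert-butyldimethylsilyloxy)-4-methoxyphenyl]chroman-3-ol, via 4'-O-methylepigallocatechin 19 (not isolated)
Conditions: H2 (1 atm), 20% Pd(OH)2/C, THF–MeOH, rt; filter, evaporate; TBSCl (4.4 equiv), imidazole, DMF, 0 °C to rt
Reagents that add atoms: tert-butyldimethylsilyl chloride, CC(C)(C)[Si](C)(C)Cl
Why: Hydrogenolysis over Pearlman's catalyst frees the four phenols without touching C2 or C3, and chemoselective silylation of the crude polyphenol follows, since phenols react far faster than the hindered axial secondary 3-OH, which should stay free at this stoichiometry.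

**Step 11**
Reactants: 21 ferulic acid
Product: 23 (E)-3-[4-(tert-butyldimethylsilyloxy)-3-methoxyphenyl]prop-2-enoic acid, via silyl ester 22 (not isolated)
Conditions: TBSCl (2.3 equiv), imidazole, DMF, rt; then AcOH–THF–H2O, rt
Reagents that add atoms: tert-butyldimethylsilyl chloride, CC(C)(C)[Si](C)(C)Cl
Why: Silylation of both acidic OH groups followed by selective solvolysis of the far more labile silyl ester in aqueous acetic acid, which leaves the aryl silyl ether and the E-alkene intact.

**Step 12**
Reactants: 20 (2R,3R)-tetra-TBS flavan-3-ol, 23 4-O-TBS-ferulic acid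
Product: 24 (2R,3R)-5,7-bis(tert-butyldimethylsilyloxy)-2-[3,5-bis(tert-butyldimethylsilyloxy)-4-methoxyphenyl]chroman-3-yl (E)-3-[4-(tert-butyldimethylsilyloxy)-3-methoxyphenyl]prop-2-enoate
Conditions: DCC, DMAP, CH2Cl2, 0 °C to rt
Reagents that add atoms: none
Why: Steglich esterification, the standard way to acylate the axial 3-OH of protected epi-series flavanols, leaves the C3–O bond untouched so that both stereocentres are retained.

**Step 13**
Reactants: 24 penta-TBS ester
Product: 25 4'-O-methylepigallocatechin-3-O-ferulate, (2R,3R), E-alkene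
Conditions: HF·pyridine, THF–pyridine, 0 °C to rt
Reagents that add atoms: none
Why: Fluoride-mediated desilylation of the five aryl silyl ethers under weakly acidic conditions spares the ester and the E-alkene, and C2 cannot epimerise because the 4'-methoxy group blocks the B-ring quinone methide pathway.

**Compound list**

| No. | Name | SMILES | Role |
|---|---|---|---|
| 1 | 2,4,6-trihydroxybenzaldehyde | O=Cc1c(O)cc(O)cc1O | starting material |
| 2 | 2,4-bis(benzyloxy)-6-hydroxybenzaldehyde | O=Cc1c(O)cc(OCc2ccccc2)cc1OCc1ccccc1 | intermediate |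
| 3 | 3,5-bis(benzyloxy)-2-(hydroxymethyl)phenol, not isolated | OCc1c(O)cc(OCc2ccccc2)cc1OCc1ccccc1 | intermediate |
| 4 | [2,4-bis(benzyloxy)-6-hydroxybenzyl]triphenylphosphonium bromide | [Br-].Oc1cc(OCc2ccccc2)cc(OCc2ccccc2)c1C[P+](c1ccccc1)(c1ccccc1)c1ccccc1 | intermediate |
| 5 | 4-O-methylgallic acid | COc1c(O)cc(cc1O)C(=O)O | starting material |
| 6 | benzyl 3,5-bis(benzyloxy)-4-methoxybenzoate | COc1c(OCc2ccccc2)cc(cc1OCc1ccccc1)C(=O)OCc1ccccc1 | intermediate |
| 7 | 3,5-bis(benzyloxy)-4-methoxybenzoic acid | COc1c(OCc2ccccc2)cc(cc1OCc1ccccc1)C(=O)O | intermediate |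
| 8 | 3,5-bis(benzyloxy)-4-methoxybenzoyl chloride, not isolated | COc1c(OCc2ccccc2)cc(cc1OCc1ccccc1)C(=O)Cl | intermediate |
| 9 | {2,4-bis(benzyloxy)-6-[3,5-bis(benzyloxy)-4-methoxybenzoyloxy]benzyl}triphenylphosphonium bromide, not isolated | [Br-].COc1c(OCc2ccccc2)cc(cc1OCc1ccccc1)C(=O)Oc1cc(OCc2ccccc2)cc(OCc2ccccc2)c1C[P+](c1ccccc1)(c1ccccc1)c1ccccc1 | intermediate |
| 10 | 4,6-bis(benzyloxy)-2-[3,5-bis(benzyloxy)-4-methoxyphenyl]benzofuran | COc1c(OCc2ccccc2)cc(cc1OCc1ccccc1)-c1cc2c(OCc3ccccc3)cc(OCc3ccccc3)cc2o1 | intermediate |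
| 11 | bromoform | BrC(Br)Br | starting material |
| 12 | 4,6-bis(benzyloxy)-1a-[3,5-bis(benzyloxy)-4-methoxyphenyl]-1,1-dibromo-1a,6b-dihydro-1H-cyclopropa[b]benzofuran, racemic, cis-fused, not isolated | COc1c(OCc2ccccc2)cc(cc1OCc1ccccc1)C12Oc3cc(OCc4ccccc4)cc(OCc4ccccc4)c3C1C2(Br)Br | intermediate |
| 13 | 5,7-bis(benzyloxy)-2-[3,5-bis(benzyloxy)-4-methoxyphenyl]-3-bromo-2-tert-butoxy-2H-chromene, racemic, not isolated | COc1c(OCc2ccccc2)cc(cc1OCc1ccccc1)C1(OC(C)(C)C)Oc2cc(OCc3ccccc3)cc(OCc3ccccc3)c2C=C1Br | intermediate |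
| 14 | 5,7-bis(benzyloxy)-2-[3,5-bis(benzyloxy)-4-methoxyphenyl]-3-bromochromenylium bromide (3-bromo-5,7,3',5'-tetrabenzyloxy-4'-methoxyflavylium bromide) | COc1c(OCc2ccccc2)cc(cc1OCc1ccccc1)-c1[o+]c2cc(OCc3ccccc3)cc(OCc3ccccc3)c2cc1Br.[Br-] | intermediate |
| 15 | 5,7-bis(benzyloxy)-2-[3,5-bis(benzyloxy)-4-methoxyphenyl]-3-bromo-2H-chromene, racemic | COc1c(OCc2ccccc2)cc(cc1OCc1ccccc1)C1Oc2cc(OCc3ccccc3)cc(OCc3ccccc3)c2C=C1Br | intermediate |
| 16 | 5,7-bis(benzyloxy)-2-[3,5-bis(benzyloxy)-4-methoxyphenyl]-3-(4,4,5,5-tetramethyl-1,3,2-dioxaborolan-2-yl)-2H-chromene, racemic, not isolated | COc1c(OCc2ccccc2)cc(cc1OCc1ccccc1)C1Oc2cc(OCc3ccccc3)cc(OCc3ccccc3)c2C=C1B1OC(C)(C)C(C)(C)O1 | intermediate |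
| 17 | 5,7-bis(benzyloxy)-2-[3,5-bis(benzyloxy)-4-methoxyphenyl]chroman-3-one, racemic | COc1c(OCc2ccccc2)cc(cc1OCc1ccccc1)C1Oc2cc(OCc3ccccc3)cc(OCc3ccccc3)c2CC1=O | intermediate |
| 18 | (2R,3R)-5,7-bis(benzyloxy)-2-[3,5-bis(benzyloxy)-4-methoxyphenyl]chroman-3-ol | O[C@@H]1Cc2c(OCc3ccccc3)cc(OCc3ccccc3)cc2O[C@@H]1c1cc(OCc2ccccc2)c(OC)c(OCc2ccccc2)c1 | intermediate |
| 19 | (2R,3R)-2-(3,5-dihydroxy-4-methoxyphenyl)chromane-3,5,7-triol (4'-O-methylepigallocatechin), not isolated | O[C@@H]1Cc2c(O)cc(O)cc2O[C@@H]1c1cc(O)c(OC)c(O)c1 | intermediate |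
| 20 | (2R,3R)-5,7-bis(tert-butyldimethylsilyloxy)-2-[3,5-bis(tert-butyldimethylsilyloxy)-4-methoxyphenyl]chroman-3-ol | O[C@@H]1Cc2c(O[Si](C)(C)C(C)(C)C)cc(O[Si](C)(C)C(C)(C)C)cc2O[C@@H]1c1cc(O[Si](C)(C)C(C)(C)C)c(OC)c(O[Si](C)(C)C(C)(C)C)c1 | intermediate |
| 21 | ferulic acid | COc1cc(/C=C/C(=O)O)ccc1O | starting material |
| 22 | tert-butyldimethylsilyl (E)-3-[4-(tert-butyldimethylsilyloxy)-3-methoxyphenyl]prop-2-enoate, not isolated | COc1cc(/C=C/C(=O)O[Si](C)(C)C(C)(C)C)ccc1O[Si](C)(C)C(C)(C)C | intermediate |
| 23 | (E)-3-[4-(tert-butyldimethylsilyloxy)-3-methoxyphenyl]prop-2-enoic acid | COc1cc(/C=C/C(=O)O)ccc1O[Si](C)(C)C(C)(C)C | intermediate |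
| 24 | (2R,3R)-penta-TBS 4'-O-methylepigallocatechin-3-O-ferulate | COc1cc(/C=C/C(=O)O[C@@H]2Cc3c(O[Si](C)(C)C(C)(C)C)cc(O[Si](C)(C)C(C)(C)C)cc3O[C@@H]2c2cc(O[Si](C)(C)C(C)(C)C)c(OC)c(O[Si](C)(C)C(C)(C)C)c2)ccc1O[Si](C)(C)C(C)(C)C | intermediate |
| 25 | 4'-O-methylepigallocatechin-3-O-ferulate | COc1cc(/C=C/C(=O)O[C@@H]2Cc3c(O)cc(O)cc3O[C@@H]2c2cc(O)c(OC)c(O)c2)ccc1O | target |

**Step count.** Total: 13 steps. Longest linear sequence: 10 steps (1, 2, 5, 6, 7, 8, 9, 10, 12, 13). The B-ring branch (3, 4, 5 and onward) is equally long.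

**Steps most likely to fail**

**Step 6 (carbon insertion).** Three processes could defeat it:
- The carbene may be consumed by base and medium faster than by the hindered trisubstituted furan bond.
- The dipolar adduct may lose the C3 proton instead of closing the three-membered ring.
- The cation may decay before it is parked as the ketal.

The fallback sets out from 7 and 2 and comes back at 17, by-passing 10 to 16. Methyllithium (2.2 equiv, THF, 0 °C) turns acid 7 into the acetophenone F1. Dry HCl in ethyl acetate at 0 °C condenses it with salicylaldehyde 2, in the classical aldol and cyclodehydration synthesis of flavylium salts, to the 3-unsubstituted flavylium chloride F2. NaBH4 in MeCN gives the flavene, drawn as the flav-2-ene F3; either double-bond isomer directs boron to C3. Hydroboration (BH3·THF) and H2O2/NaOH oxidation give the racemic 2,3-trans-flavan-3-ol F4. Dess–Martin oxidation then gives 17.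

**Step 9 (dynamic kinetic resolution).** Enolisation at C2 may be slower than reduction of the slow-reacting enantiomer. Facial and cis selectivity may also be poor, because the carbonyl group is not conjugated to an arene.

The fallback sets out from 17 and comes back at 18. L-Selectride in THF at −78 °C attacks anti to the 2-aryl group and gives the racemic cis-flavan-3-ol F5. Acylation with (1S,4R)-camphanoyl chloride (DMAP, pyridine, CH2Cl2) gives two diastereomers, the (2R,3R)-camphanate F6 and the (2S,3S)-camphanate F7. They are separated by crystallisation or chromatography. LiOH in THF–MeOH–H2O releases 18 from F6.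

**Step 8 (bromine to carbonyl).** Oxidative addition at the hindered bromide may be slow, protodebromination may compete, and the base-sensitive ketone may suffer oxidative degradation at C2 during the perborate stage.

The fallback sets out from 15 and comes back at 17. It uses a C–N bond and hydrolysis in place of a C–B bond and oxidation. Buchwald–Hartwig-type amination of the alkenyl bromide with morpholine (Pd2(dba)3, BINAP, NaOtBu, toluene, 80 °C) gives the morpholine enamine F8. Mild hydrolysis (aq oxalic acid, THF, rt) gives 17 without any oxidant.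

**Further compounds**
F1 | step 6 | 1-[3,5-bis(benzyloxy)-4-methoxyphenyl]ethanone | COc1c(OCc2ccccc2)cc(cc1OCc1ccccc1)C(C)=O
F2 | step 6 | 5,7-bis(benzyloxy)-2-[3,5-bis(benzyloxy)-4-methoxyphenyl]chromenylium chloride | COc1c(OCc2ccccc2)cc(cc1OCc1ccccc1)-c1[o+]c2cc(OCc3ccccc3)cc(OCc3ccccc3)c2cc1.[Cl-]
F3 | step 6 | 5,7-bis(benzyloxy)-2-[3,5-bis(benzyloxy)-4-methoxyphenyl]-4H-chromene (flav-2-ene) | COc1c(OCc2ccccc2)cc(cc1OCc1ccccc1)C1=CCc2c(OCc3ccccc3)cc(OCc3ccccc3)cc2O1
F4 | step 6 | racemic 2,3-trans-5,7-bis(benzyloxy)-2-[3,5-bis(benzyloxy)-4-methoxyphenyl]chroman-3-ol, (2R,3S) plus (2S,3R) | O[C@H]1Cc2c(OCc3ccccc3)cc(OCc3ccccc3)cc2O[C@@H]1c1cc(OCc2ccccc2)c(OC)c(OCc2ccccc2)c1.O[C@@H]1Cc2c(OCc3ccccc3)cc(OCc3ccccc3)cc2O[C@H]1c1cc(OCc2ccccc2)c(OC)c(OCc2ccccc2)c1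
F5 | step 9 | racemic 2,3-cis-5,7-bis(benzyloxy)-2-[3,5-bis(benzyloxy)-4-methoxyphenyl]chroman-3-ol, (2R,3R) plus (2S,3S) | O[C@@H]1Cc2c(OCc3ccccc3)cc(OCc3ccccc3)cc2O[C@@H]1c1cc(OCc2ccccc2)c(OC)c(OCc2ccccc2)c1.O[C@H]1Cc2c(OCc3ccccc3)cc(OCc3ccccc3)cc2O[C@H]1c1cc(OCc2ccccc2)c(OC)c(OCc2ccccc2)c1
F6 | step 9 | (2R,3R)-5,7-bis(benzyloxy)-2-[3,5-bis(benzyloxy)-4-methoxyphenyl]chroman-3-yl (1S,4R)-camphanate | O=C(O[C@@H]1Cc2c(OCc3ccccc3)cc(OCc3ccccc3)cc2O[C@@H]1c1cc(OCc2ccccc2)c(OC)c(OCc2ccccc2)c1)[C@@]12CC[C@@](C)(C(=O)O1)C2(C)C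
F7 | step 9 | (2S,3S)-5,7-bis(benzyloxy)-2-[3,5-bis(benzyloxy)-4-methoxyphenyl]chroman-3-yl (1S,4R)-camphanate | O=C(O[C@H]1Cc2c(OCc3ccccc3)cc(OCc3ccccc3)cc2O[C@H]1c1cc(OCc2ccccc2)c(OC)c(OCc2ccccc2)c1)[C@@]12CC[C@@](C)(C(=O)O1)C2(C)C
F8 | step 8 | 4-{5,7-bis(benzyloxy)-2-[3,5-bis(benzyloxy)-4-methoxyphenyl]-2H-chromen-3-yl}morpholine, racemic | COc1c(OCc2ccccc2)cc(cc1OCc1ccccc1)C1Oc2cc(OCc3ccccc3)cc(OCc3ccccc3)c2C=C1N1CCOCC1
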